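The route rests on disconnecting rings A and B of the labdane together across C1–C2 and C5–C10. The tetrasubstituted C8=C9 alkene of ring B lies within the four-carbon link C6–C9 between the ring-fusion carbons C5 and C10, so it can serve as a rigid Z tether. One intramolecular Diels–Alder reaction, catalysed by a chiral oxazaborolidinium ion, then closes both rings, forms two C–C bonds and sets C5 and C10 (trans fusion). Its precursor is an acyclic pentaene: a methyl 2-vinyl-2-enoate diene (C2–C5, ester on C4) joined through C6–C7 and the Z C8=C9 alkene to an isopropenyl dienophile (C10=C1), with the silyl-protected C11–C16 chain on C9.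

Key step: step 12

Remark on the chemistry: labdane numbering is used for all atoms that end up in the target (C19 is the ester carbon on C4, C18 the methyl group added in step 14); the sense of face selection by the catalyst in step 12 cannot be derived from precedent, so the (S)-oxazaborolidine is written and its commercially available mirror image would be taken if the opposite sense were found.

Step 1
Reactants: 1 3-methylbut-2-en-1-ol (prenol)
Product: 2 tert-butyl(dimethyl)[(3-methylbut-2-en-1-yl)oxy]silane
Conditions: t-BuMe2SiCl, imidazole, CH2Cl2, 0 °C to rt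
Reagents that add atoms: tert-butyldimethylsilyl chloride, CC(C)(C)[Si](C)(C)Cl
Why: Imidazole-mediated silylation of a primary allylic alcohol is routine, and the tert-butyldimethylsilyl ether is chosen because it should survive the organolithium, hydride, palladium and low-temperature Lewis-acid steps ahead and leave with fluoride at the end.

Step 2
Reactants: 2 tert-butyl(dimethyl)[(3-methylbut-2-en-1-yl)oxy]silane
Product: 3 (2E)-4-{[tert-butyl(dimethyl)silyl]oxy}-2-methylbut-2-en-1-ol
Conditions: SeO2 (cat.), t-BuOOH, salicylic acid (cat.), CH2Cl2, 0 °C to rt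
Reagents that add atoms: tert-butyl hydroperoxide, CC(C)(C)OO (its oxygen is delivered through SeO2, O=[Se]=O)
Why: SeO2-catalysed allylic oxidation (ene reaction followed by [2,3]-sigmatropic shift, with t-BuOOH as terminal oxidant) is known to hydroxylate the methyl group trans to the chain of a 2-methylalk-2-ene, which fixes the E geometry of the later C13=C14 alkene.

Step 3
Reactants: 3 (2E)-4-{[tert-butyl(dimethyl)silyl]oxy}-2-methylbut-2-en-1-ol
Product: 4 {[(2E)-4-bromo-3-methylbut-2-en-1-yl]oxy}(tert-butyl)dimethylsilane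
Conditions: CBr4, PPh3, CH2Cl2, 0 °C
Reagents that add atoms: carbon tetrabromide, BrC(Br)(Br)Br
Why: Appel bromination converts the primary allylic alcohol to the bromide under neutral conditions by SN2 displacement of the oxyphosphonium group, without touching the alkene geometry or the silyl ether.

Step 4
Reactants: 5 methyl 2-methyl-3-oxobutanoate; 4 {[(2E)-4-bromo-3-methylbut-2-en-1-yl]oxy}(tert-butyl)dimethylsilane
Product: 7 methyl (6E)-8-{[tert-butyl(dimethyl)silyl]oxy}-2,6-dimethyl-3-oxooct-6-enoate (racemic at C2), via keto ester dianion 6 (not isolated)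
Conditions: NaH, THF, 0 °C; n-BuLi, 0 °C; then 4, 0 °C to rt
Reagents that add atoms: none
Why: Dianion gamma-alkylation of a beta-keto ester: the doubly deprotonated keto ester reacts at its more basic terminal carbon with the primary allylic bromide by SN2 displacement, forming the C11–C12 bond and delivering C7, C8, C17, C9 and C11 in one piece (the C2 stereocentre of 7 is of no consequence because it becomes sp2 in step 5).

Step 5
Reactants: 7 methyl (6E)-8-{[tert-butyl(dimethyl)silyl]oxy}-2,6-dimethyl-3-oxooct-6-enoate
Product: 8 methyl (2Z,6E)-8-{[tert-butyl(dimethyl)silyl]oxy}-2,6-dimethyl-3-{[(trifluoromethyl)sulfonyl]oxy}octa-2,6-dienoate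
Conditions: (CF3SO2)2O, sat. aq. LiOH, toluene, 5 °C
Reagents that add atoms: trifluoromethanesulfonic anhydride, O=S(=O)(OS(=O)(=O)C(F)(F)F)C(F)(F)F
Why: Enol triflation of the lithium-chelated enolate, in which lithium bridges the ketone and ester oxygens, should place the triflate cis to the ester (Z), which is the geometry that later holds C7 and C10 on the same side of the C8=C9 alkene.

Step 6
Reactants: 8 methyl (2Z,6E)-8-{[tert-butyl(dimethyl)silyl]oxy}-2,6-dimethyl-3-{[(trifluoromethyl)sulfonyl]oxy}octa-2,6-dienoate; 9 4,4,5,5-tetramethyl-2-(prop-1-en-2-yl)-1,3,2-dioxaborolane (isopropenylboronic acid pinacol ester)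
Product: 10 methyl (2Z,6E)-8-{[tert-butyl(dimethyl)silyl]oxy}-2,6-dimethyl-3-(prop-1-en-2-yl)octa-2,6-dienoate
Conditions: Pd(PPh3)4 (5 mol %), K3PO4, 1,4-dioxane/H2O, 60 °C
Reagents that add atoms: none
Why: Suzuki–Miyaura coupling of an electron-poor alkenyl triflate with an alkenylboronate proceeds through oxidative addition, transmetalation and reductive elimination with retention of alkene geometry when zerovalent palladium carries PPh3, so the isopropenyl group (C10, C20, C1) should end up cis to the ester carbon C7.

Step 7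
Reactants: 10 methyl (2Z,6E)-8-{[tert-butyl(dimethyl)silyl]oxy}-2,6-dimethyl-3-(prop-1-en-2-yl)octa-2,6-dienoate
Product: 11 (2Z,6E)-8-{[tert-butyl(dimethyl)silyl]oxy}-2,6-dimethyl-3-(prop-1-en-2-yl)octa-2,6-dien-1-ol
Conditions: iBu2AlH (2.5 equiv), CH2Cl2, −78 °C; aq. potassium sodium tartrate work-up
Reagents that add atoms: none
Why: 1,2-Reduction of a conjugated ester by iBu2AlH at low temperature is reliable and leaves the tetrasubstituted alkene geometry, the diene and the silyl ether untouched.

Step 8
Reactants: 11 (2Z,6E)-8-{[tert-butyl(dimethyl)silyl]oxy}-2,6-dimethyl-3-(prop-1-en-2-yl)octa-2,6-dien-1-ol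
Product: 12 {[(2E,6Z)-8-bromo-3,7-dimethyl-6-(prop-1-en-2-yl)octa-2,6-dien-1-yl]oxy}(tert-butyl)dimethylsilane
Conditions: N-bromosuccinimide, Me2S, CH2Cl2, −20 to 0 °C; used at once
Reagents that add atoms: N-bromosuccinimide, O=C1CCC(=O)N1Br
Why: Bromination through the alkoxysulfonium salt formed from N-bromosuccinimide and Me2S replaces the allylic hydroxyl by SN2 attack of bromide under non-acidic conditions at low temperature, which should avoid ionisation of the dienylic system and loss of the Z geometry.

Step 9
Reactants: 12 {[(2E,6Z)-8-bromo-3,7-dimethyl-6-(prop-1-en-2-yl)octa-2,6-dien-1-yl]oxy}(tert-butyl)dimethylsilane; 13 3-bromoprop-1-yne (propargyl bromide)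
Product: 16 methyl (6Z,10E)-12-{[tert-butyl(dimethyl)silyl]oxy}-6,10-dimethyl-7-(prop-1-en-2-yl)dodeca-6,10-dien-2-ynoate, via 1,3-dilithiopropyne 14 (not isolated), via lithium acetylide 15 (not isolated)
Conditions: 13, n-BuLi (2 equiv per 13), Me2NCH2CH2NMe2, Et2O/hexane, −78 °C; then 12, −78 °C to rt; then ClCO2Me, −78 °C
Reagents that add atoms: methyl chloroformate, COC(=O)Cl
Why: Propargylation with 1,3-dilithiopropyne, known for primary allylic bromides, should occur at the sp3 carbon of the dianion by SN2 displacement at C7 (the SN2' position C9 is fully substituted), and the lithium acetylide left over is acylated in the same flask by methyl chloroformate, giving the C6–C7 bond and the C4–C19 bond in one operation.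

Step 10
Reactants: 16 methyl (6Z,10E)-12-{[tert-butyl(dimethyl)silyl]oxy}-6,10-dimethyl-7-(prop-1-en-2-yl)dodeca-6,10-dien-2-ynoate
Product: 17 methyl (2E,6Z,10E)-12-{[tert-butyl(dimethyl)silyl]oxy}-6,10-dimethyl-7-(prop-1-en-2-yl)-2-(tributylstannyl)dodeca-2,6,10-trienoate
Conditions: Bu3SnH (1.1 equiv, slow addition), Pd(PPh3)4 (2 mol %), THF, 0 °C
Reagents that add atoms: tributyltin hydride, CCCC[SnH](CCCC)CCCC
Why: Palladium-catalysed hydrostannation of a 2-ynoate is a syn addition that places tin on the carbon next to the ester, so H on C5 and tin on C4 become cis and the chain carbon C6 ends up cis to the ester, as the diene requires.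

Step 11
Reactants: 17 methyl (2E,6Z,10E)-12-{[tert-butyl(dimethyl)silyl]oxy}-6,10-dimethyl-7-(prop-1-en-2-yl)-2-(tributylstannyl)dodeca-2,6,10-trienoate; 18 bromoethene (vinyl bromide)
Product: 19 methyl (2Z,6Z,10E)-12-{[tert-butyl(dimethyl)silyl]oxy}-2-ethenyl-6,10-dimethyl-7-(prop-1-en-2-yl)dodeca-2,6,10-trienoate (the acyclic pentaene)
Conditions: 18 (1 M in THF, 3 equiv), Pd(PPh3)4 (5 mol %), CuI (20 mol %), DMF, 40 °C, sealed vessel
Reagents that add atoms: none
Why: Stille coupling of the alkenylstannane with vinyl bromide (CuI as transmetalation promoter) replaces tin by the vinyl group with retention, so C6 stays trans to the vinyl group and the C2=C3–C4=C5 diene can reach the s-cis conformation.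

Step 12
Reactants: 19 methyl (2Z,6Z,10E)-12-{[tert-butyl(dimethyl)silyl]oxy}-2-ethenyl-6,10-dimethyl-7-(prop-1-en-2-yl)dodeca-2,6,10-trienoate
Product: 20 methyl (4aS,8aR)-5-[(3E)-5-{[tert-butyl(dimethyl)silyl]oxy}-3-methylpent-3-en-1-yl]-4a,6-dimethyl-3,4,4a,7,8,8a-hexahydronaphthalene-1-carboxylate (trans-fused; 5R,10S in labdane numbering)
Conditions: (S)-1-(2-methylphenyl)-3,3-diphenyltetrahydro-1H,3H-pyrrolo[1,2-c][1,3,2]oxazaborole (20 mol %), (CF3SO2)2NH (18 mol %), CH2Cl2 (0.02 M), −78 to −20 °C
Reagents that add atoms: none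
Why: Proposed new method: the boron cation should bind the ester carbonyl, lower the LUMO of the C2=C3–C4=C5 diene and shield one of its faces, after which the electron-rich C10=C1 alkene (the open terminus of the C8=C9–C10=C1 unit) adds in a concerted, asynchronous [4+2] cycloaddition with inverse electron demand that forms C1–C2 and C5–C10; the closest known reaction types are thermal intramolecular Diels–Alder reactions of deca-1,3,9-trienes, Lewis-acid-promoted cycloadditions of 2-alkoxycarbonyl dienes and oxazaborolidinium-catalysed Diels–Alder reactions of unsaturated esters, but an enantioselective version with the activating ester on the diene has no precedent. Ring A is the cyclohexene generated by the cycloaddition itself, and ring B is closed by the C5–C10 bond as a six-membered ring in the fused (type 1) mode, exo with respect to both reacting alkenes, across the C6–C7–C8=C9 tether. C5 and C10 are set together: their relative configuration (trans fusion) should follow from the transition state with the tether carbon C9 exo and the small C10 methyl group endo, which keeps the bulky tetrasubstituted C8=C9 unit with C17 and the C11 chain away from the diene, and their absolute configuration (5R,10S, bonding at the Si face of C5 and the Re face of C10) has to come from the face of the ester-bound diene left open by the catalyst. Regiochemistry needs no control by the reagent, because the Z C8=C9 alkene holds C7 and C10 cis, only the pairing C5–C10/C1–C2 gives two six-membered rings (any other pairing would need a four-membered or a bridged ring) and the C8=C9–C10=C1 unit cannot serve as the diene since C8 is fully substituted. The E placement of C6 on C4=C5 secured in steps 10 and 11 allows the s-cis diene, and the low temperature should suppress the thermal [1,5]-hydrogen shift from C7 to C1 that the cis arrangement of C7 and C10 would otherwise permit. The weak point is that the tether forces the electrophilic carbon C5 to bond to the substituted carbon C10 against the intrinsic polarity of the two partners, so the rate gain by the Lewis acid and the level of enantioselectivity are open.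

Step 13
Reactants: 20 methyl (4aS,8aR)-5-[(3E)-5-{[tert-butyl(dimethyl)silyl]oxy}-3-methylpent-3-en-1-yl]-4a,6-dimethyl-3,4,4a,7,8,8a-hexahydronaphthalene-1-carboxylate
Product: 21 methyl (4aS,8aS)-5-[(3E)-5-{[tert-butyl(dimethyl)silyl]oxy}-3-methylpent-3-en-1-yl]-4a,6-dimethyl-1,2,3,4,4a,7,8,8a-octahydronaphthalene-1-carboxylate (both C4 epimers)
Conditions: Mg turnings, MeOH, 0 °C to rt
Reagents that add atoms: none
Why: Dissolving-metal conjugate reduction by Mg in MeOH (electron transfer to the unsaturated ester and protonation by the solvent) saturates only the C3=C4 bond, since isolated tri- and tetrasubstituted alkenes and silyl ethers do not react, and the mixture of C4 epimers is of no consequence because C4 becomes an enolate carbon in step 14.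

Step 14
Reactants: 21 methyl (4aS,8aS)-5-[(3E)-5-{[tert-butyl(dimethyl)silyl]oxy}-3-methylpent-3-en-1-yl]-4a,6-dimethyl-1,2,3,4,4a,7,8,8a-octahydronaphthalene-1-carboxylate
Product: 23 methyl (1S,4aS,8aR)-5-[(3E)-5-{[tert-butyl(dimethyl)silyl]oxy}-3-methylpent-3-en-1-yl]-1,4a,6-trimethyl-1,2,3,4,4a,7,8,8a-octahydronaphthalene-1-carboxylate, via lithium ester enolate 22 (not isolated)
Conditions: LiN(iPr)2 (commercial solution), THF, −78 to 0 °C; MeI, −78 °C to rt
Reagents that add atoms: iodomethane, CI
Why: Ester enolate alkylation: MeI should approach the exocyclic enolate carbon C4 along the equatorial direction on the alpha face, away from the axial C10 methyl group on the beta face, so the new methyl group (C18) becomes equatorial and the ester (C19) axial, which is the 4S configuration of the target.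

Step 15
Reactants: 23 methyl (1S,4aS,8aR)-5-[(3E)-5-{[tert-butyl(dimethyl)silyl]oxy}-3-methylpent-3-en-1-yl]-1,4a,6-trimethyl-1,2,3,4,4a,7,8,8a-octahydronaphthalene-1-carboxylate
Product: 25 methyl (1S,4aS,8aR)-5-[(3E)-5-(acetyloxy)-3-methylpent-3-en-1-yl]-1,4a,6-trimethyl-1,2,3,4,4a,7,8,8a-octahydronaphthalene-1-carboxylate (CNP0206695.1), via primary allylic alcohol 24 (not isolated)
Conditions: Bu4NF, THF, 0 °C to rt; then Ac2O, 4-(dimethylamino)pyridine (cat.), rt
Reagents that add atoms: acetic anhydride, CC(=O)OC(C)=O
Why: Fluoride-induced cleavage of the Si–O bond followed in the same flask by 4-(dimethylamino)pyridine-catalysed acetylation of the liberated primary allylic alcohol touches no stereocentre and no alkene.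

Compound list
1 | 3-methylbut-2-en-1-ol (prenol) | CC(C)=CCO | starting material
2 | tert-butyl(dimethyl)[(3-methylbut-2-en-1-yl)oxy]silane | CC(C)=CCO[Si](C)(C)C(C)(C)C | intermediate
3 | (2E)-4-{[tert-butyl(dimethyl)silyl]oxy}-2-methylbut-2-en-1-ol | OC/C(C)=C/CO[Si](C)(C)C(C)(C)C | intermediate
4 | {[(2E)-4-bromo-3-methylbut-2-en-1-yl]oxy}(tert-butyl)dimethylsilane | BrC/C(C)=C/CO[Si](C)(C)C(C)(C)C | intermediate
5 | methyl 2-methyl-3-oxobutanoate | COC(=O)C(C)C(C)=O | starting material
6 | sodium lithium dianion of 5 (bis-enolate, not isolated) | [Li]OC(=C)C(C)=C(OC)O[Na] | intermediate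
7 | methyl (6E)-8-{[tert-butyl(dimethyl)silyl]oxy}-2,6-dimethyl-3-oxooct-6-enoate (racemic at C2) | COC(=O)C(C)C(=O)CC/C(C)=C/CO[Si](C)(C)C(C)(C)C | intermediate
8 | methyl (2Z,6E)-8-{[tert-butyl(dimethyl)silyl]oxy}-2,6-dimethyl-3-{[(trifluoromethyl)sulfonyl]oxy}octa-2,6-dienoate | COC(=O)/C(C)=C(OS(=O)(=O)C(F)(F)F)/CC/C(C)=C/CO[Si](C)(C)C(C)(C)C | intermediate
9 | 4,4,5,5-tetramethyl-2-(prop-1-en-2-yl)-1,3,2-dioxaborolane | CC(=C)B1OC(C)(C)C(C)(C)O1 | starting material
10 | methyl (2Z,6E)-8-{[tert-butyl(dimethyl)silyl]oxy}-2,6-dimethyl-3-(prop-1-en-2-yl)octa-2,6-dienoate | COC(=O)/C(C)=C(C(C)=C)/CC/C(C)=C/CO[Si](C)(C)C(C)(C)C | intermediate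
11 | (2Z,6E)-8-{[tert-butyl(dimethyl)silyl]oxy}-2,6-dimethyl-3-(prop-1-en-2-yl)octa-2,6-dien-1-ol | OC/C(C)=C(C(C)=C)/CC/C(C)=C/CO[Si](C)(C)C(C)(C)C | intermediate
12 | {[(2E,6Z)-8-bromo-3,7-dimethyl-6-(prop-1-en-2-yl)octa-2,6-dien-1-yl]oxy}(tert-butyl)dimethylsilane | BrC/C(C)=C(C(C)=C)/CC/C(C)=C/CO[Si](C)(C)C(C)(C)C | intermediate
13 | 3-bromoprop-1-yne (propargyl bromide) | C#CCBr | starting material
14 | 1,3-dilithiopropyne (not isolated) | [Li]CC#C[Li] | intermediate
15 | lithium acetylide of the C6–C7 coupled enyne (not isolated) | [Li]C#CCC/C(C)=C(C(C)=C)/CC/C(C)=C/CO[Si](C)(C)C(C)(C)C | intermediate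
16 | methyl (6Z,10E)-12-{[tert-butyl(dimethyl)silyl]oxy}-6,10-dimethyl-7-(prop-1-en-2-yl)dodeca-6,10-dien-2-ynoate | COC(=O)C#CCC/C(C)=C(C(C)=C)/CC/C(C)=C/CO[Si](C)(C)C(C)(C)C | intermediate
17 | methyl (2E,6Z,10E)-12-{[tert-butyl(dimethyl)silyl]oxy}-6,10-dimethyl-7-(prop-1-en-2-yl)-2-(tributylstannyl)dodeca-2,6,10-trienoate | COC(=O)/C([Sn](CCCC)(CCCC)CCCC)=C\CC/C(C)=C(C(C)=C)/CC/C(C)=C/CO[Si](C)(C)C(C)(C)C | intermediate
18 | bromoethene (vinyl bromide) | C=CBr | starting material
19 | methyl (2Z,6Z,10E)-12-{[tert-butyl(dimethyl)silyl]oxy}-2-ethenyl-6,10-dimethyl-7-(prop-1-en-2-yl)dodeca-2,6,10-trienoate (acyclic pentaene, precursor of the key step) | C=C/C(C(=O)OC)=C/CC/C(C)=C(/CC/C(C)=C/CO[Si](C)(C)C(C)(C)C)\C(C)=C | intermediate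
20 | methyl (4aS,8aR)-5-[(3E)-5-{[tert-butyl(dimethyl)silyl]oxy}-3-methylpent-3-en-1-yl]-4a,6-dimethyl-3,4,4a,7,8,8a-hexahydronaphthalene-1-carboxylate (methyl 15-silyloxy-18-norlabda-3,8,13E-trien-19-oate; 5R,10S; trans-fused) | COC(=O)C1=CCC[C@]2(C)C(CC/C(C)=C/CO[Si](C)(C)C(C)(C)C)=C(C)CC[C@@H]12 | intermediate
21 | methyl (4aS,8aS)-5-[(3E)-5-{[tert-butyl(dimethyl)silyl]oxy}-3-methylpent-3-en-1-yl]-4a,6-dimethyl-1,2,3,4,4a,7,8,8a-octahydronaphthalene-1-carboxylate (methyl 15-silyloxy-18-norlabda-8,13E-dien-19-oate; both C4 epimers) | COC(=O)C1CCC[C@]2(C)C(CC/C(C)=C/CO[Si](C)(C)C(C)(C)C)=C(C)CC[C@@H]12 | intermediate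
22 | lithium enolate of 21 (exocyclic at C4, not isolated) | COC(O[Li])=C1CCC[C@]2(C)C(CC/C(C)=C/CO[Si](C)(C)C(C)(C)C)=C(C)CC[C@@H]12 | intermediate
23 | methyl (1S,4aS,8aR)-5-[(3E)-5-{[tert-butyl(dimethyl)silyl]oxy}-3-methylpent-3-en-1-yl]-1,4a,6-trimethyl-1,2,3,4,4a,7,8,8a-octahydronaphthalene-1-carboxylate (methyl 15-silyloxylabda-8,13E-dien-19-oate; 4S,5R,10S) | COC(=O)[C@@]1(C)CCC[C@]2(C)C(CC/C(C)=C/CO[Si](C)(C)C(C)(C)C)=C(C)CC[C@@H]12 | intermediate
24 | methyl (1S,4aS,8aR)-5-[(3E)-5-hydroxy-3-methylpent-3-en-1-yl]-1,4a,6-trimethyl-1,2,3,4,4a,7,8,8a-octahydronaphthalene-1-carboxylate (methyl 15-hydroxylabda-8,13E-dien-19-oate, not isolated) | COC(=O)[C@@]1(C)CCC[C@]2(C)C(CC/C(C)=C/CO)=C(C)CC[C@@H]12 | intermediate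
25 | methyl (1S,4aS,8aR)-5-[(3E)-5-(acetyloxy)-3-methylpent-3-en-1-yl]-1,4a,6-trimethyl-1,2,3,4,4a,7,8,8a-octahydronaphthalene-1-carboxylate (methyl 15-acetoxylabda-8,13E-dien-19-oate; 4S,5R,10S; CNP0206695.1) | COC(=O)[C@@]1(C)CCC[C@]2(C)C(CC/C(C)=C/COC(C)=O)=C(C)CC[C@@H]12 | target

Total step count: 15
Longest linear sequence: 15 steps (from 1 to 25)

Steps most likely to fail

Step 12. The Lewis acid may not accelerate the cycloaddition enough against the polarity mismatch. In that case acid-induced isomerisation or oligomerisation of the diene units, loss of the silyl ether, incomplete catalyst turnover, or poor face and exo/endo selection could take over. The fallback uses known chemistry and sets out from 19. The cycloaddition is run thermally without catalyst (toluene, about 150 °C, sealed vessel, high dilution, 2,6-di-tert-butyl-4-methylphenol as radical inhibitor). This should give the trans-fused adduct as the racemate, that is 20 together with the mirror-image cycloadduct F1, any cis-fused isomer being removed on silica. The two enantiomers are then separated by preparative chromatography on a chiral stationary phase (cellulose tris(3,5-dimethylphenylcarbamate) on silica), and the route is rejoined at 20.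

Step 9. The dienylic bromide may ionise or undergo halogen–metal exchange in contact with the strongly basic dianion, and the dianion may react through its allenyl terminus or at the remote diene terminus C1. The fallback sets out from 12. The bromide is alkylated with 3-lithio-1-(trimethylsilyl)propyne F2 (made from 1-(trimethylsilyl)propyne and n-BuLi, THF, −78 °C), in which silicon blocks the alkyne terminus and directs attack to the propargylic carbon, to give the trimethylsilyl enyne F3. K2CO3 in MeOH then removes the silyl group to give the terminal enyne F4. Deprotonation with n-BuLi and acylation with ClCO2Me converts F4 through the lithium acetylide 15 into 16, where the route is rejoined.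

Step 11. Transmetalation from the hindered, electron-poor alpha-stannyl enoate may be slow, so that protodestannylation or homocoupling competes with the coupling. The fallback sets out from 17. Iododestannylation (I2, CH2Cl2, 0 °C) should proceed with retention to give the alpha-iodo enoate F5. This is coupled in the reversed polarity sense by a Suzuki–Miyaura reaction with vinylboronic acid pinacol ester (Pd(PPh3)4, K3PO4, THF/H2O, 50 °C), which returns to the route at 19.

Further compounds
F1 | step 12 | mirror-image cycloadduct, methyl (4aR,8aS)-5-[(3E)-5-{[tert-butyl(dimethyl)silyl]oxy}-3-methylpent-3-en-1-yl]-4a,6-dimethyl-3,4,4a,7,8,8a-hexahydronaphthalene-1-carboxylate (formed with 20 as the racemate) | COC(=O)C1=CCC[C@@]2(C)C(CC/C(C)=C/CO[Si](C)(C)C(C)(C)C)=C(C)CC[C@H]12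
F2 | step 9 | 3-lithio-1-(trimethylsilyl)propyne | [Li]CC#C[Si](C)(C)C
F3 | step 9 | tert-butyl{[(2E,6Z)-3,7-dimethyl-6-(prop-1-en-2-yl)-11-(trimethylsilyl)undeca-2,6-dien-10-yn-1-yl]oxy}dimethylsilane (trimethylsilyl enyne) | C[Si](C)(C)C#CCC/C(C)=C(C(C)=C)/CC/C(C)=C/CO[Si](C)(C)C(C)(C)C
F4 | step 9 | tert-butyl{[(2E,6Z)-3,7-dimethyl-6-(prop-1-en-2-yl)undeca-2,6-dien-10-yn-1-yl]oxy}dimethylsilane (terminal enyne) | C#CCC/C(C)=C(C(C)=C)/CC/C(C)=C/CO[Si](C)(C)C(C)(C)C
F5 | step 11 | methyl (2E,6Z,10E)-12-{[tert-butyl(dimethyl)silyl]oxy}-2-iodo-6,10-dimethyl-7-(prop-1-en-2-yl)dodeca-2,6,10-trienoate (alpha-iodo enoate) | COC(=O)/C(I)=C\CC/C(C)=C(C(C)=C)/CC/C(C)=C/CO[Si](C)(C)C(C)(C)C
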